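The earlier runs and the new flask were generated by integration for an exercise; scatter was added.

Every first end group charged stands at any moment free, in a link, in a ring or in side product, so these percentages add to the whole, and one that joins a ring is lost to the links.

| flask | first end groups | second end groups | remark | time |
|---|---|---|---|---|
| Saturday's | 0.050 M | 0.051 M | run made earlier |  |
| Wednesday's | 0.050 M | 0.025 M | run made earlier |  |
| Thursday's | 0.050 M | 0.10 M | run made earlier |  |
| Tuesday's | 0.025 M | 0.051 M | run made earlier |  |
| west | 0.050 M (fed, over 1.5 min) | 0.0510 M | all else is in the flask from the start; the feed brings no volume worth counting | 2.5 min |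
| south-east | 0.050 M (in portions, 3, over 1.5 min) | 0.0510 M | first portion at the start, last at 1.5 min | 2.5 min |
| south | 0.050 M | 0.0510 M (fed, over 1.5 min) | all else is in the flask from the start; the feed brings no volume worth counting | 2.5 min |
| north | 0.050 M | 0.0510 M | everything together at the start | 2.5 min |

| run | time / s | links / % | rings / % | first end groups / % |
|---|---|---|---|---|
| Saturday's | 10.0 | 12.4 | 6.5 | 80.4 |
| Saturday's | 20.0 | 20.5 | 12.1 | 65.9 |
| Saturday's | 30.0 | 24.8 | 17.2 | 55.5 |
| Saturday's | 50.0 | 29.3 | 23.7 | 41.4 |
| Saturday's | 60.0 | 30.3 | 27.0 | 35.6 |
| Saturday's | 90.0 | 32.3 | 33.6 | 26.4 |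
| Wednesday's | 10.0 | 6.3 | 7.0 | 87.1 |
| Wednesday's | 15.0 | 7.7 | 9.8 | 81.3 |
| Wednesday's | 25.0 | 11.1 | 15.8 | 72.1 |
| Wednesday's | 40.0 | 12.6 | 23.9 | 62.1 |
| Wednesday's | 80.0 | 11.8 | 30.0 | 53.7 |
| Wednesday's | 120 | 10.9 | 29.8 | 51.0 |
| Thursday's | 20.0 | 36.8 | 10.0 | 49.2 |
| Thursday's | 40.0 | 49.6 | 15.9 | 28.0 |
| Thursday's | 60.0 | 55.8 | 19.9 | 17.6 |
| Thursday's | 80.0 | 58.5 | 22.4 | 10.9 |
| Thursday's | 90.0 | 59.6 | 22.6 | 8.6 |
| Thursday's | 120 | 60.1 | 24.0 | 5.8 |
| Tuesday's | 10.0 | 14.4 | 5.5 | 80.0 |
| Tuesday's | 30.0 | 29.4 | 17.1 | 51.9 |
| Tuesday's | 60.0 | 39.5 | 25.3 | 31.8 |
| Tuesday's | 80.0 | 41.8 | 30.2 | 23.9 |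
| Tuesday's | 120 | 45.1 | 34.5 | 13.5 |

(scatter of a reading: 0.5 percentage points)

- a species is counted by the first end groups in it: one side product counts as two
- on the list of suspects stand: first end groups + second end groups -> links; first end groups + second end groups -> rings; second end groups <-> dormant form; first end groups + links -> side product

1. the flask with the highest share of links in links plus rings ("all alike" if they lie within 1.5 percentage points) (west / south-east / south / north / all alike)
2. share of links in links plus rings at the end, west
3. share of links in links plus rings at the end, south-east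
4. share of links in links plus rings at the end, south
5. share of links in links plus rings at the end, north

With twice the second end groups, Saturday's run has rings of 6.5% against Wednesday's 7.0% at 10.0 s, but links of 12.4% against 6.3%. So links per ring follow [second end groups]. Saturday's charge times rings over links reads 0.0267 M, and Thursday's reads 0.0272 M. This is the break-even level: the free [second end groups] at which links and rings form equally, a selectivity factor in concentration units.

North has Saturday's charges, so at the start it makes 65.6% links, and Saturday's run carries it to 90.0 s. Between 60.0 s and 90.0 s rings grow at 0.00710 s⁻¹ per first end group, while first end groups decay at 0.00997 s⁻¹, so rings take 71.2% of what is spent. Continuing to 2.5 min leaves 14.5% free and brings rings to 42.1%. With links held at 32.3%, we reckon north's share at 43.4%.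

Holding links is the weak link. By the balance, 3.4 percentage points remain for links and side product, and if links took all of it the share would be 45.9%. We commit to that range.

In south the feed of second end groups, 5.67 × 10⁻⁴ M s⁻¹, exceeds the rings' take at the full charge of first end groups, 3.55 × 10⁻⁴ M s⁻¹. Mid-feed we reckon that this leaves about 0.00953 M, below break-even, so we put south's share at 26.3%.

Saturday's late links per ring imply 0.00810 M free, less than the 0.0180 M the count leaves. We take the difference to be dormant form. West and south-east feed first end groups into that drain, so we rank them below north, above south.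

The forecast gave west 39.5%, south-east 40.7%, south 22%, north 44%, best north, since “North uses second ends while they are still free”.

The flasks give west 39.5%, south-east 41.5%, south 23.1%, north 43.2%; highest is north.

    first end groups + second end groups → links (k = 0.330 M⁻¹ s⁻¹)
    first end groups + second end groups → rings, rate k2*[first end groups] as long as [second end groups] is above zero (k = 0.00750 s⁻¹)
    second end groups ⇌ dormant form (K = 2.30, k = 0.00640 s⁻¹)
    first end groups + links → side product (k = 0.0870 M⁻¹ s⁻¹)

South at 2.50 min holds 19.8% of its first end groups free, with free second end groups at 0.00497 M, below break-even. Reckoned with our break-even level as read from the runs, links take 15.7% of what is still to come at that level, so we expect rings near 75.0%. With links held at 17.5%, the reckoned share is 18.9%. South read at 10.0 min holds rings of 74.7%, links of 16.7%, and a share of 18.3%.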